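**Retrosynthetic overview**
1. End game: 22 ⇐ 21 (O‑debenzylation) ⇐ 20 (dioxane hydrolysis) ⇐ 19 (CHO → CH2OH). These steps only remove masks and return the carbon on C3 to the alcohol level.
2. Key disconnection: the bond between C1 of the guaiacyl ring and C2 of the dihydrofuran ring. Aldehyde 19 ⇐ flat benzofuran‑3‑ylmethanol 14 + arenediazonium salt 18, by a dearomative, enantioselective redox‑relay Heck–Matsuda arylation. One operation joins the halves, turns the furan ring into the dihydrofuran ring and sets C2 and C3.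
3. Enabling feature: the array O1–C2(H)(aryl)–C3(H)–CH2OH of the dihydrofuran ring is the retron of an allylic alcohol C2=C3–CH2OH that is also the enol‑ether bond of a benzofuran. After syn insertion the C2–H lies anti to Pd, so only the CH2OH hydrogens can be eliminated.
4. Side chain (carbinol carbon–aryl‑bearing carbon bond, both stereocentres): Evans syn aldol of benzofuran‑5‑carbaldehyde 4 with arylacetyl imide 8, then reductive removal of the auxiliary.
5. Ring order: the three benzene rings are bought. The furan ring comes first (steps 1–2, from 5‑iodovanillin), then a temporary 1,3‑dioxane (step 6). The furan becomes the dihydrofuran in step 11 and the dioxane is opened in step 13.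

Key step: step 11

Assumption: the sense of induction of the PyOx ligand on this new alkene class cannot be read from precedent. The enantiomer used is the one that delivers the aryl group to the C2‑Re face, and both enantiomers are commercially available.

Step 1
Reactants: 1 5‑iodovanillin; 2 methyl propiolate
Product: 3 methyl (2E)‑3‑(4‑formyl‑2‑iodo‑6‑methoxyphenoxy)prop‑2‑enoate
Conditions: DABCO (10 mol %), CH2Cl2, 0 °C → rt
Reagents that add atoms: none
Why: Amine‑catalysed oxa‑Michael addition of the acidic phenol to the ynoate should give the (E)‑β‑aryloxyacrylate without touching the aldehyde or the C–I bond.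

Step 2
Reactants: 3 methyl (2E)‑3‑(4‑formyl‑2‑iodo‑6‑methoxyphenoxy)prop‑2‑enoate
Product: 4 methyl 5‑formyl‑7‑methoxy‑1‑benzofuran‑3‑carboxylate
Conditions: Pd(OAc)2 (5 mol %), PPh3 (10 mol %), NaHCO3, n‑Bu4NCl, DMF, 100 °C
Reagents that add atoms: none
Why: Intramolecular Heck reaction (5‑endo‑trig mode, known for 2‑haloaryl β‑aryloxy‑ and β‑arylaminoacrylates), in which aryl‑Pd adds to the ester‑bearing carbon of the push‑pull alkene and loss of HPdI is driven by formation of the aromatic furan ring.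

Step 3
Reactants: 5 (4‑benzyloxy‑3‑methoxyphenyl)acetic acid; 6 (4S)‑4‑benzyl‑1,3‑oxazolidin‑2‑one
Product: 8 (4S)‑4‑benzyl‑3‑[(4‑benzyloxy‑3‑methoxyphenyl)acetyl]‑1,3‑oxazolidin‑2‑one, via mixed pivalic anhydride 7 (not isolated)
Conditions: PivCl, Et3N, THF, −20 °C; then LiCl, 6, −20 °C → rt
Reagents that add atoms: pivaloyl chloride CC(C)(C)C(=O)Cl (atoms kept only in 7)
Why: Mixed‑anhydride N‑acylation of the oxazolidinone, with attack at the unhindered arylacetyl carbonyl of 7 and the auxiliary stereocentre untouched.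

Step 4
Reactants: 8 (4S)‑4‑benzyl‑3‑[(4‑benzyloxy‑3‑methoxyphenyl)acetyl]‑1,3‑oxazolidin‑2‑one; 4 methyl 5‑formyl‑7‑methoxy‑1‑benzofuran‑3‑carboxylate
Product: 11 methyl 5‑{(1S,2S)‑3‑[(4S)‑4‑benzyl‑2‑oxo‑1,3‑oxazolidin‑3‑yl]‑2‑(4‑benzyloxy‑3‑methoxyphenyl)‑1‑hydroxy‑3‑oxopropyl}‑7‑methoxy‑1‑benzofuran‑3‑carboxylate, via (Z)‑boron enolate 9 (not isolated), via boron aldolate 10 (not isolated)
Conditions: n‑Bu2BOTf, Et3N, CH2Cl2, −78 → 0 °C; 4, −78 → 0 °C; then pH 7 buffer, MeOH, 30 % H2O2, 0 °C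
Reagents that add atoms: di‑n‑butylboron triflate CCCCB(CCCC)OS(=O)(=O)C(F)(F)F (atoms kept only in 9 and 10)
Why: Evans syn aldol, in which soft enolisation gives the (Z)‑boron enolate 9, which adds to the aldehyde through a closed chair transition state on the enolate face away from the auxiliary benzyl group and so sets both side‑chain stereocentres (1S,2S, syn), after which buffered peroxide frees the alcohol from 10.

Step 5
Reactants: 11 syn‑aldol adduct
Product: 12 methyl 5‑[(1S,2R)‑2‑(4‑benzyloxy‑3‑methoxyphenyl)‑1,3‑dihydroxypropyl]‑7‑methoxy‑1‑benzofuran‑3‑carboxylate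
Conditions: LiBH4, MeOH (1 equiv), THF, 0 °C
Reagents that add atoms: none
Why: Reductive removal of the auxiliary with LiBH4, where the exocyclic imide carbonyl is far more electrophilic than the C3 ester (a vinylogous carbonate conjugated to O1) and the fast cold reduction outruns retro‑aldol cleavage and α‑epimerisation (the descriptor at the aryl‑bearing carbon becomes R only through CIP priority).

Step 6
Reactants: 12 diol ester
Product: 13 methyl 5‑[(4S,5R)‑5‑(4‑benzyloxy‑3‑methoxyphenyl)‑2,2‑dimethyl‑1,3‑dioxan‑4‑yl]‑7‑methoxy‑1‑benzofuran‑3‑carboxylate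
Conditions: Me2C(OMe)2, PPTS (cat.), CH2Cl2, rt
Reagents that add atoms: 2,2‑dimethoxypropane COC(C)(C)OC
Why: Acid‑catalysed transacetalisation closes the six‑membered cis‑4,5‑diaryl‑1,3‑dioxane without touching a stereocentre, so that the C3 hydroxymethyl will later be the only free hydroxyl.

Step 7
Reactants: 13 acetonide ester
Product: 14 {5‑[(4S,5R)‑5‑(4‑benzyloxy‑3‑methoxyphenyl)‑2,2‑dimethyl‑1,3‑dioxan‑4‑yl]‑7‑methoxy‑1‑benzofuran‑3‑yl}methanol
Conditions: LiAlH4, THF, 0 °C; aq. NaOH work‑up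
Reagents that add atoms: none
Why: Standard hydride reduction of an ester to the primary alcohol, with acetonide, benzyl ether and benzofuran ring inert to LiAlH4 at 0 °C.

Step 8
Reactants: 15 2‑methoxy‑4‑nitrophenol
Product: 16 1‑(benzyloxy)‑2‑methoxy‑4‑nitrobenzene
Conditions: BnBr, K2CO3, DMF, rt → 60 °C
Reagents that add atoms: benzyl bromide BrCc1ccccc1
Why: Williamson etherification of the acidic nitrophenol.

Step 9
Reactants: 16 1‑(benzyloxy)‑2‑methoxy‑4‑nitrobenzene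
Product: 17 4‑(benzyloxy)‑3‑methoxyaniline
Conditions: H2 (1 atm), 5 % Pt/C (sulfided), EtOAc, rt
Reagents that add atoms: none
Why: Chemoselective catalytic hydrogenation of the nitro group, since sulfided platinum does not hydrogenolyse benzyl aryl ethers.

Step 10
Reactants: 17 4‑(benzyloxy)‑3‑methoxyaniline
Product: 18 4‑(benzyloxy)‑3‑methoxybenzenediazonium tetrafluoroborate
Conditions: t‑BuONO, 48 % aq. HBF4, EtOH, 0 °C; precipitation with Et2O
Reagents that add atoms: tert‑butyl nitrite CC(C)(C)ON=O; tetrafluoroboric acid [H+].F[B-](F)(F)F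
Why: Diazotisation with an alkyl nitrite in the presence of HBF4, from which the p‑alkoxy‑stabilised tetrafluoroborate salt should precipitate and keep in the cold.

Step 11
Reactants: 14 benzofuran‑3‑ylmethanol with the dioxane side chain; 18 4‑(benzyloxy)‑3‑methoxybenzenediazonium tetrafluoroborate
Product: 19 (2S,3S)‑2‑(4‑benzyloxy‑3‑methoxyphenyl)‑5‑[(4S,5R)‑5‑(4‑benzyloxy‑3‑methoxyphenyl)‑2,2‑dimethyl‑1,3‑dioxan‑4‑yl]‑7‑methoxy‑2,3‑dihydro‑1‑benzofuran‑3‑carbaldehyde (2,3‑trans)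
Conditions: Pd2(dba)3 (5 mol %), 4‑tert‑butyl‑2‑[5‑(trifluoromethyl)pyridin‑2‑yl]‑4,5‑dihydrooxazole (15 mol %; the enantiomer that gives the (2S,3S) aldehyde), 2,6‑di‑tert‑butyl‑4‑methylpyridine, 18 (1.5 equiv), DMF, rt, dark
Reagents that add atoms: none
Why: Proposed new method: oxidative addition of 18 to Pd(0) gives a cationic (PyOx)Pd–aryl that binds the C2=C3 bond of the furan ring of 14 (the least aromatic bond of the benzofuran, at once an enol ether and an allylic alcohol) and inserts it syn, aryl to C2 and Pd to C3; because C2–H then lies anti to Pd, re‑aromatising β‑hydride elimination is geometrically closed, so Pd can only take a hydrogen of the exocyclic CH2OH, re‑insert with H to C3 and leave from the carbinol carbon as Pd(0) and H+ to give the aldehyde. The closest known reaction types are the enantioselective redox‑relay Heck–Matsuda arylation of acyclic alkenols with PyOx ligands, the C2‑selective Pd‑catalysed arylation of benzofurans with arenediazonium salts, and the intramolecular dearomative Heck reaction of 2,3‑disubstituted benzofurans and indoles that ends by exocyclic β‑hydride elimination; new is their intermolecular, enantioselective union on a benzofuran‑3‑ylmethanol. No ring is closed: the furan ring is dearomatised to the 2,3‑dihydrofuran ring of the target. C2 is set by the ligand, which selects the C2‑Re face in the insertion independently of the remote dioxane stereocentres, and C3 is set by the suprafacial Pd–H shift, which puts H on the face that carries the aryl group and hence the formyl group trans, also the thermodynamic arrangement of this epimerisable centre. Regioselectivity (aryl to C2) is secured by the O1 polarisation of the enol ether toward cationic Pd, by unsubstituted C2 against fully substituted C3 and by η3‑benzyl stabilisation of Pd at C3, and chemoselectivity by the CH2OH being the only free hydroxyl and the only source of a syn β‑hydrogen. The hindered pyridine takes up HBF4, so that the acetonide and the acid‑labile hetero‑benzylic alcohol should survive.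

Step 12
Reactants: 19 trans‑aldehyde
Product: 20 {(2S,3R)‑2‑(4‑benzyloxy‑3‑methoxyphenyl)‑5‑[(4S,5R)‑5‑(4‑benzyloxy‑3‑methoxyphenyl)‑2,2‑dimethyl‑1,3‑dioxan‑4‑yl]‑7‑methoxy‑2,3‑dihydro‑1‑benzofuran‑3‑yl}methanol
Conditions: NaBH4, THF–MeOH, −20 → 0 °C
Reagents that add atoms: none
Why: Borohydride 1,2‑reduction of the aldehyde, run at once and cold so that enolisation (C3 epimerisation, β‑aryloxide loss) gets no time, with no stereocentre touched and C3 becoming R only through CIP priority.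

Step 13
Reactants: 20 acetonide alcohol
Product: 21 (1S,2R)‑2‑(4‑benzyloxy‑3‑methoxyphenyl)‑1‑[(2S,3R)‑2‑(4‑benzyloxy‑3‑methoxyphenyl)‑3‑(hydroxymethyl)‑7‑methoxy‑2,3‑dihydro‑1‑benzofuran‑5‑yl]propane‑1,3‑diol
Conditions: AcOH–THF–H2O (3:1:1), 35–40 °C
Reagents that add atoms: none
Why: Mild aqueous‑acid hydrolysis of the isopropylidene acetal, done while both phenols are still benzylated so that no p‑quinone methide can form at C2, and weak enough not to ionise the benzylic C–O bonds.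

Step 14
Reactants: 21 bis(benzyl ether)
Product: 22 (1S,2R)‑1‑[(2S,3R)‑2‑(4‑hydroxy‑3‑methoxyphenyl)‑3‑(hydroxymethyl)‑7‑methoxy‑2,3‑dihydro‑1‑benzofuran‑5‑yl]‑2‑(4‑hydroxy‑3‑methoxyphenyl)propane‑1,3‑diol (target)
Conditions: H2 (1 atm), 10 % Pd/C, EtOAc–EtOH, rt
Reagents that add atoms: none
Why: Hydrogenolysis of the two benzyl aryl ethers under neutral conditions at 1 atm, where O‑benzyl cleavage is much faster than cleavage of the secondary benzylic alcohol or of the cyclic C2–O1 benzylic ether.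

**Compound list**
1 | 5‑iodovanillin (4‑hydroxy‑3‑iodo‑5‑methoxybenzaldehyde) | COc1cc(C=O)cc(I)c1O | starting material
2 | methyl propiolate | C#CC(=O)OC | starting material
3 | methyl (2E)‑3‑(4‑formyl‑2‑iodo‑6‑methoxyphenoxy)prop‑2‑enoate | COC(=O)/C=C/Oc1c(I)cc(C=O)cc1OC | intermediate
4 | methyl 5‑formyl‑7‑methoxy‑1‑benzofuran‑3‑carboxylate | COC(=O)c1coc2c(OC)cc(C=O)cc12 | intermediate
5 | (4‑benzyloxy‑3‑methoxyphenyl)acetic acid | COc1cc(CC(=O)O)ccc1OCc1ccccc1 | starting material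
6 | (4S)‑4‑benzyl‑1,3‑oxazolidin‑2‑one | O=C1N[C@@H](Cc2ccccc2)CO1 | starting material
7 | (4‑benzyloxy‑3‑methoxyphenyl)acetic pivalic anhydride (not isolated) | COc1cc(CC(=O)OC(=O)C(C)(C)C)ccc1OCc1ccccc1 | intermediate
8 | (4S)‑4‑benzyl‑3‑[(4‑benzyloxy‑3‑methoxyphenyl)acetyl]‑1,3‑oxazolidin‑2‑one | COc1cc(CC(=O)N2[C@@H](Cc3ccccc3)COC2=O)ccc1OCc1ccccc1 | intermediate
9 | (Z)‑di‑n‑butylboron enolate of 8 (not isolated) | CCCCB(CCCC)O/C(=C\c1ccc(OCc2ccccc2)c(OC)c1)N1[C@@H](Cc2ccccc2)COC1=O | intermediate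
10 | di‑n‑butylborinate (boron aldolate) of 11 (not isolated) | COC(=O)c1coc2c(OC)cc([C@@H](OB(CCCC)CCCC)[C@@H](C(=O)N3[C@@H](Cc4ccccc4)COC3=O)c3ccc(OCc4ccccc4)c(OC)c3)cc12 | intermediate
11 | methyl 5‑{(1S,2S)‑3‑[(4S)‑4‑benzyl‑2‑oxo‑1,3‑oxazolidin‑3‑yl]‑2‑(4‑benzyloxy‑3‑methoxyphenyl)‑1‑hydroxy‑3‑oxopropyl}‑7‑methoxy‑1‑benzofuran‑3‑carboxylate | COC(=O)c1coc2c(OC)cc([C@@H](O)[C@@H](C(=O)N3[C@@H](Cc4ccccc4)COC3=O)c3ccc(OCc4ccccc4)c(OC)c3)cc12 | intermediate
12 | methyl 5‑[(1S,2R)‑2‑(4‑benzyloxy‑3‑methoxyphenyl)‑1,3‑dihydroxypropyl]‑7‑methoxy‑1‑benzofuran‑3‑carboxylate | COC(=O)c1coc2c(OC)cc([C@@H](O)[C@@H](CO)c3ccc(OCc4ccccc4)c(OC)c3)cc12 | intermediate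
13 | methyl 5‑[(4S,5R)‑5‑(4‑benzyloxy‑3‑methoxyphenyl)‑2,2‑dimethyl‑1,3‑dioxan‑4‑yl]‑7‑methoxy‑1‑benzofuran‑3‑carboxylate | COC(=O)c1coc2c(OC)cc([C@H]3OC(C)(C)OC[C@H]3c3ccc(OCc4ccccc4)c(OC)c3)cc12 | intermediate
14 | {5‑[(4S,5R)‑5‑(4‑benzyloxy‑3‑methoxyphenyl)‑2,2‑dimethyl‑1,3‑dioxan‑4‑yl]‑7‑methoxy‑1‑benzofuran‑3‑yl}methanol | OCc1coc2c(OC)cc([C@H]3OC(C)(C)OC[C@H]3c3ccc(OCc4ccccc4)c(OC)c3)cc12 | intermediate
15 | 2‑methoxy‑4‑nitrophenol | COc1cc([N+](=O)[O-])ccc1O | starting material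
16 | 1‑(benzyloxy)‑2‑methoxy‑4‑nitrobenzene | COc1cc([N+](=O)[O-])ccc1OCc1ccccc1 | intermediate
17 | 4‑(benzyloxy)‑3‑methoxyaniline | COc1cc(N)ccc1OCc1ccccc1 | intermediate
18 | 4‑(benzyloxy)‑3‑methoxybenzenediazonium tetrafluoroborate | COc1cc([N+]#N)ccc1OCc1ccccc1.F[B-](F)(F)F | intermediate
19 | (2S,3S)‑2‑(4‑benzyloxy‑3‑methoxyphenyl)‑5‑[(4S,5R)‑5‑(4‑benzyloxy‑3‑methoxyphenyl)‑2,2‑dimethyl‑1,3‑dioxan‑4‑yl]‑7‑methoxy‑2,3‑dihydro‑1‑benzofuran‑3‑carbaldehyde | COc1cc([C@H]2Oc3c(OC)cc([C@H]4OC(C)(C)OC[C@H]4c4ccc(OCc5ccccc5)c(OC)c4)cc3[C@@H]2C=O)ccc1OCc1ccccc1 | intermediate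
20 | {(2S,3R)‑2‑(4‑benzyloxy‑3‑methoxyphenyl)‑5‑[(4S,5R)‑5‑(4‑benzyloxy‑3‑methoxyphenyl)‑2,2‑dimethyl‑1,3‑dioxan‑4‑yl]‑7‑methoxy‑2,3‑dihydro‑1‑benzofuran‑3‑yl}methanol | COc1cc([C@H]2Oc3c(OC)cc([C@H]4OC(C)(C)OC[C@H]4c4ccc(OCc5ccccc5)c(OC)c4)cc3[C@@H]2CO)ccc1OCc1ccccc1 | intermediate
21 | (1S,2R)‑2‑(4‑benzyloxy‑3‑methoxyphenyl)‑1‑[(2S,3R)‑2‑(4‑benzyloxy‑3‑methoxyphenyl)‑3‑(hydroxymethyl)‑7‑methoxy‑2,3‑dihydro‑1‑benzofuran‑5‑yl]propane‑1,3‑diol | COc1cc([C@H]2Oc3c(OC)cc([C@@H](O)[C@@H](CO)c4ccc(OCc5ccccc5)c(OC)c4)cc3[C@@H]2CO)ccc1OCc1ccccc1 | intermediate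
22 | (1S,2R)‑1‑[(2S,3R)‑2‑(4‑hydroxy‑3‑methoxyphenyl)‑3‑(hydroxymethyl)‑7‑methoxy‑2,3‑dihydro‑1‑benzofuran‑5‑yl]‑2‑(4‑hydroxy‑3‑methoxyphenyl)propane‑1,3‑diol | COc1cc([C@H]2Oc3c(OC)cc([C@@H](O)[C@@H](CO)c4ccc(O)c(OC)c4)cc3[C@@H]2CO)ccc1O | target

**Total step count:** 14
**Longest linear sequence:** 10 steps (1, 2, 4, 5, 6, 7, 11, 12, 13, 14)

**Steps most likely to fail**

Step 11.
- What may go wrong: slow or unselective migratory insertion into the aromatic C2=C3 bond, loss of Pd with re‑aromatisation, ring opening by β‑aryloxide elimination, or weak facial discrimination by the ligand.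
- The fallback uses known chemistry. It makes the same bond on a chromone and then contracts the ring by one carbon. It sets out from 1 (and uses 8) and comes back at 21.
- Carbonylative Sonogashira annulation of 1 with trimethylsilylacetylene (PdCl2(dppf), CO, Et2NH, silyl group lost in the amine medium) should give 8‑methoxy‑4‑oxo‑4H‑chromene‑6‑carbaldehyde F1.
- Catalytic asymmetric conjugate addition of (4‑benzyloxy‑3‑methoxyphenyl)boronic acid to the chromone C2=C3 bond follows (Pd(OCOCF3)2/t‑BuPyOx, NH4PF6, H2O, ClCH2CH2Cl, 60 °C, ligand enantiomer chosen for 2S). It should give (2S)‑2‑(4‑benzyloxy‑3‑methoxyphenyl)‑8‑methoxy‑4‑oxo‑3,4‑dihydro‑2H‑chromene‑6‑carbaldehyde F2.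
- Oxidative ring contraction uses PhI(OAc)2 and catalytic H2SO4 in HC(OMe)3. The enol ether is iodinated at C3 anti to the C2 aryl group, the fused aryl carbon shifts from C4 to C3, and C4 is extruded as the ester carbon. This should give methyl (2S,3S)‑2‑(4‑benzyloxy‑3‑methoxyphenyl)‑5‑formyl‑7‑methoxy‑2,3‑dihydro‑1‑benzofuran‑3‑carboxylate F3, with the trans relation relayed from C2.
- Evans syn aldol of F3 with 8 under the conditions of step 4 should give methyl (2S,3S)‑5‑{(1S,2S)‑3‑[(4S)‑4‑benzyl‑2‑oxo‑1,3‑oxazolidin‑3‑yl]‑2‑(4‑benzyloxy‑3‑methoxyphenyl)‑1‑hydroxy‑3‑oxopropyl}‑2‑(4‑benzyloxy‑3‑methoxyphenyl)‑7‑methoxy‑2,3‑dihydro‑1‑benzofuran‑3‑carboxylate F4. LiBH4 should then reduce imide and aliphatic ester together to 21.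

Step 13.
- What may go wrong: acid‑induced ionisation of the p‑alkoxybenzylic C–O bond of the side chain, with epimerisation of the carbinol centre or capture by solvent.
- The fallback does without the dioxane altogether. It sets out from 12 and comes back at 21.
- Excess LiAlH4 (THF, 0 °C) should reduce the ester of 12 to (1S,2R)‑2‑(4‑benzyloxy‑3‑methoxyphenyl)‑1‑[3‑(hydroxymethyl)‑7‑methoxy‑1‑benzofuran‑5‑yl]propane‑1,3‑diol F5.
- The arylation of step 11 is run on this free triol with 18. The side‑chain hydroxyls are insulated from the alkene by the benzene ring and cannot act as relay termini. This should give (2S,3S)‑2‑(4‑benzyloxy‑3‑methoxyphenyl)‑5‑[(1S,2R)‑2‑(4‑benzyloxy‑3‑methoxyphenyl)‑1,3‑dihydroxypropyl]‑7‑methoxy‑2,3‑dihydro‑1‑benzofuran‑3‑carbaldehyde F6.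
- NaBH4 as in step 12 should then give 21 without any acidic step.

Step 2.
- What may go wrong: sluggish 5‑endo closure, with competing reductive loss of iodine and base‑induced cleavage of the aryloxyacrylate at 100 °C.
- The fallback builds the furan ring by alkyne annulation. It sets out from 1 and comes back at 4.
- Larock heteroannulation of 1 with methyl 3‑(trimethylsilyl)propiolate (Pd(OAc)2, LiCl, Na2CO3, DMF, 100 °C) should place the bulky silyl group next to oxygen and give methyl 5‑formyl‑7‑methoxy‑2‑(trimethylsilyl)‑1‑benzofuran‑3‑carboxylate F7.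
- Fluoride‑induced protodesilylation (TBAF, wet THF, 0 °C) should then give 4.

**Further compounds**
F1 | step 11 | 8‑methoxy‑4‑oxo‑4H‑chromene‑6‑carbaldehyde | O=c1ccoc2c(OC)cc(C=O)cc12
F2 | step 11 | (2S)‑2‑(4‑benzyloxy‑3‑methoxyphenyl)‑8‑methoxy‑4‑oxo‑3,4‑dihydro‑2H‑chromene‑6‑carbaldehyde | COc1cc([C@H]2Oc3c(OC)cc(C=O)cc3C(=O)C2)ccc1OCc1ccccc1
F3 | step 11 | methyl (2S,3S)‑2‑(4‑benzyloxy‑3‑methoxyphenyl)‑5‑formyl‑7‑methoxy‑2,3‑dihydro‑1‑benzofuran‑3‑carboxylate | COc1cc([C@H]2Oc3c(OC)cc(C=O)cc3[C@@H]2C(=O)OC)ccc1OCc1ccccc1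
F4 | step 11 | methyl (2S,3S)‑5‑{(1S,2S)‑3‑[(4S)‑4‑benzyl‑2‑oxo‑1,3‑oxazolidin‑3‑yl]‑2‑(4‑benzyloxy‑3‑methoxyphenyl)‑1‑hydroxy‑3‑oxopropyl}‑2‑(4‑benzyloxy‑3‑methoxyphenyl)‑7‑methoxy‑2,3‑dihydro‑1‑benzofuran‑3‑carboxylate | COc1cc([C@H]2Oc3c(OC)cc([C@@H](O)[C@@H](C(=O)N4[C@@H](Cc5ccccc5)COC4=O)c4ccc(OCc5ccccc5)c(OC)c4)cc3[C@@H]2C(=O)OC)ccc1OCc1ccccc1
F5 | step 13 | (1S,2R)‑2‑(4‑benzyloxy‑3‑methoxyphenyl)‑1‑[3‑(hydroxymethyl)‑7‑methoxy‑1‑benzofuran‑5‑yl]propane‑1,3‑diol | OCc1coc2c(OC)cc([C@@H](O)[C@@H](CO)c3ccc(OCc4ccccc4)c(OC)c3)cc12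
F6 | step 13 | (2S,3S)‑2‑(4‑benzyloxy‑3‑methoxyphenyl)‑5‑[(1S,2R)‑2‑(4‑benzyloxy‑3‑methoxyphenyl)‑1,3‑dihydroxypropyl]‑7‑methoxy‑2,3‑dihydro‑1‑benzofuran‑3‑carbaldehyde | COc1cc([C@H]2Oc3c(OC)cc([C@@H](O)[C@@H](CO)c4ccc(OCc5ccccc5)c(OC)c4)cc3[C@@H]2C=O)ccc1OCc1ccccc1
F7 | step 2 | methyl 5‑formyl‑7‑methoxy‑2‑(trimethylsilyl)‑1‑benzofuran‑3‑carboxylate | COC(=O)c1c([Si](C)(C)C)oc2c(OC)cc(C=O)cc12
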